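**Plan**
- Retrosynthesis: the C4 carbinol is taken back to the ketone, ring C is cut at C2–C3, the ketone at C4–C4a, and the prenyl group at C5'.
- Enabling feature: C2 is a CH2 bound to O1 and to C3, so it can be the methyl carbon of one of the two equivalent ortho-methoxy groups of a 2,4,6-trimethoxyphenyl ketone whose α-carbon (C3) carries ring B; the other ortho-methoxy ends as the 5-oxygen.
- Forward: ring B is made as a bromo lactone (the lactone masks O2', so O4' is silylated alone), opened to a Weinreb amide, silylated at O2', prenylated and joined to lithiated ring A; diazo transfer and carbenoid C–H insertion then close ring C.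
- End game: O2' is unmasked and methylated, the peri 5-OMe is cleaved by chelation, and the 5-OH is silylated.
- Stereochemistry: both centres come from one transfer-hydrogenative dynamic kinetic resolution with RuCl(p-cymene)[(R,R)-TsDPEN] (4R from the catalyst, 3R by equilibration at C3 and cis delivery); fluoride then frees the phenols.

Key step: step 9

Assumption: locants follow the isoflavan skeleton (O1, C2, C3, C4, ring A C4a–C8a, ring B C1'–C6'); the target SMILES is read as the cis-(3R,4R) isomer; O2' carries a silyl ether in the key step because an ortho-acetate could transfer its acyl group to the enolate during diazo transfer.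

**Route**

Step 1
Reactants: 1 2,4-dihydroxyphenylacetic acid
Product: 2 (5-bromo-2,4-dihydroxyphenyl)acetic acid
Conditions: NBS (1.0 equiv), MeCN, −20 → 0 °C
Reagents that add atoms: N-bromosuccinimide, BrN1C(=O)CCC1=O
Why: Electrophilic aromatic bromination should go to C5, which is para to the 2-OH, ortho to the 4-OH and unhindered, whereas C3 lies between both hydroxyls.

Step 2
Reactants: 2 (5-bromo-2,4-dihydroxyphenyl)acetic acid
Product: 3 5-bromo-6-hydroxybenzofuran-2(3H)-one
Conditions: p-TsOH·H2O (cat.), toluene, reflux, Dean–Stark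
Reagents that add atoms: none
Why: Acid-catalysed lactonisation of a 2-hydroxyphenylacetic acid with azeotropic removal of water closes the five-membered lactone on O2' only, which leaves the later O4' as the single free phenol.

Step 3
Reactants: 3 5-bromo-6-hydroxybenzofuran-2(3H)-one
Product: 4 5-bromo-6-(triisopropylsilyloxy)benzofuran-2(3H)-one
Conditions: TIPSCl, imidazole, CH2Cl2, 0 °C → rt
Reagents that add atoms: triisopropylsilyl chloride, CC(C)[Si](Cl)(C(C)C)C(C)C
Why: Silylation of the only free phenol with a silyl chloride and imidazole is routine and installs the group that protects O4' to the end.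

Step 4
Reactants: 4 5-bromo-6-(triisopropylsilyloxy)benzofuran-2(3H)-one
Product: 5 2-[5-bromo-2-hydroxy-4-(triisopropylsilyloxy)phenyl]-N-methoxy-N-methylacetamide
Conditions: MeNH(OMe)·HCl, AlMe3, CH2Cl2, 0 °C → rt; aq. HCl (0.5 M) work-up
Reagents that add atoms: N,O-dimethylhydroxylamine hydrochloride, CNOC.Cl
Why: Weinreb aminolysis of a lactone by the aluminium amide formed in the flask opens the strained aryl ester and releases the O2' phenol.

Step 5
Reactants: 5 2-[5-bromo-2-hydroxy-4-(triisopropylsilyloxy)phenyl]-N-methoxy-N-methylacetamide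
Product: 6 2-[5-bromo-2-(tert-butyldimethylsilyloxy)-4-(triisopropylsilyloxy)phenyl]-N-methoxy-N-methylacetamide
Conditions: TBSCl, imidazole, DMF, rt
Reagents that add atoms: tert-butyldimethylsilyl chloride, CC(C)(C)[Si](C)(C)Cl
Why: Standard phenol silylation gives O2' a group with no C–H next to oxygen and no carbonyl, and one that is more base-labile than the O4' silyl ether.

Step 6
Reactants: 6 2-[5-bromo-2-(tert-butyldimethylsilyloxy)-4-(triisopropylsilyloxy)phenyl]-N-methoxy-N-methylacetamide; 7 tributyl(3-methylbut-2-en-1-yl)stannane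
Product: 8 2-[2-(tert-butyldimethylsilyloxy)-5-(3-methylbut-2-en-1-yl)-4-(triisopropylsilyloxy)phenyl]-N-methoxy-N-methylacetamide
Conditions: Pd(PPh3)4 (5 mol %), DMF, 95 °C
Reagents that add atoms: none
Why: Stille coupling of an aryl bromide with an allylic stannane under neutral conditions should give the linear prenyl arene, since reductive elimination takes place at the less substituted allyl terminus.

Step 7
Reactants: 9 1,3,5-trimethoxybenzene; 8 2-[2-(tert-butyldimethylsilyloxy)-5-(3-methylbut-2-en-1-yl)-4-(triisopropylsilyloxy)phenyl]-N-methoxy-N-methylacetamide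
Product: 11 2-[2-(tert-butyldimethylsilyloxy)-5-(3-methylbut-2-en-1-yl)-4-(triisopropylsilyloxy)phenyl]-1-(2,4,6-trimethoxyphenyl)ethan-1-one, via 2,4,6-trimethoxyphenyllithium 10 (not isolated)
Conditions: 9, n-BuLi, THF, 0 °C → rt; then 8 (inverse addition), −78 → 0 °C; aq. NH4Cl
Reagents that add atoms: none
Why: Lithiation of 1,3,5-trimethoxybenzene between two methoxy groups followed by Weinreb ketone synthesis should stop at the ketone because the chelated tetrahedral adduct survives until work-up, and low temperature limits enolisation of the amide.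

Step 8
Reactants: 11 2-[2-(tert-butyldimethylsilyloxy)-5-(3-methylbut-2-en-1-yl)-4-(triisopropylsilyloxy)phenyl]-1-(2,4,6-trimethoxyphenyl)ethan-1-one
Product: 12 2-diazo-2-[2-(tert-butyldimethylsilyloxy)-5-(3-methylbut-2-en-1-yl)-4-(triisopropylsilyloxy)phenyl]-1-(2,4,6-trimethoxyphenyl)ethan-1-one
Conditions: 4-nitrobenzenesulfonyl azide, DBU, MeCN, 0 °C
Reagents that add atoms: 4-nitrobenzenesulfonyl azide, [O-][N+](=O)c1ccc(cc1)S(=O)(=O)N=[N+]=[N-]
Why: Direct Regitz diazo transfer to a benzyl ketone with an electron-poor sulfonyl azide and DBU is established for α-aryl ketones, and the silyl ether at O2' cannot undergo the acyl transfer to the enolate that an ester would risk.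

Step 9
Reactants: 12 2-diazo-2-[2-(tert-butyldimethylsilyloxy)-5-(3-methylbut-2-en-1-yl)-4-(triisopropylsilyloxy)phenyl]-1-(2,4,6-trimethoxyphenyl)ethan-1-one
Product: 13 racemic 3-[2-(tert-butyldimethylsilyloxy)-5-(3-methylbut-2-en-1-yl)-4-(triisopropylsilyloxy)phenyl]-5,7-dimethoxychroman-4-one
Conditions: Rh2(OAc)4 (2 mol %), CH2Cl2, 40 °C, slow addition of 12 by syringe pump, final 0.005 M
Reagents that add atoms: none
Why: Proposed new method: Rh2(OAc)4 expels N2 from 12 to give a rhodium carbenoid at C3, stabilised by the ring B aryl donor and the ketone acceptor, which inserts into a C–H bond of one of the two equivalent ortho-methoxy groups of ring A through a three-centre transition state in which the ether oxygen stabilises the developing positive charge. The closest known reactions are the dirhodium-catalysed C–H insertion of 2-alkoxyaryl α-diazoketones next to the ether oxygen giving chroman-4-ones, the intramolecular insertion of α-aryl-α-diazoketones, and the insertion of aryl-substituted carbenoids into methyl ether C–H bonds; their combination on a methoxy C–H is untested. Ring C closes as a six-membered ring by formal 1,6-insertion, forming the C2–C3 bond. C3 is formed racemic and stays enolisable, so no stereocontrol is asked of this step and the centre is fixed in step 14. The step needs insertion into the ring A methoxy C–H over all other paths: the O2' silyl ether offers no C–H next to oxygen and its oxygen could only give a four-membered ylide, the oxonium ylide at a ring A methoxy oxygen should revert because a 1,2-methyl shift is slow, and slow addition at high dilution suppresses carbene dimerisation and intermolecular cyclopropanation of the trisubstituted prenyl alkene.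

Step 10
Reactants: 13 racemic 3-[2-(tert-butyldimethylsilyloxy)-5-(3-methylbut-2-en-1-yl)-4-(triisopropylsilyloxy)phenyl]-5,7-dimethoxychroman-4-one
Product: 14 racemic 3-[2-hydroxy-5-(3-methylbut-2-en-1-yl)-4-(triisopropylsilyloxy)phenyl]-5,7-dimethoxychroman-4-one
Conditions: K2CO3 (0.3 equiv), MeOH/THF, 0 °C, monitored
Reagents that add atoms: none
Why: Base-mediated methanolysis cleaves aryl tert-butyldimethylsilyl ethers much faster than aryl triisopropylsilyl ethers, so O2' should be released alone, and epimerisation at C3 is irrelevant at the racemic stage.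

Step 11
Reactants: 14 racemic 3-[2-hydroxy-5-(3-methylbut-2-en-1-yl)-4-(triisopropylsilyloxy)phenyl]-5,7-dimethoxychroman-4-one
Product: 15 racemic 5,7-dimethoxy-3-[2-methoxy-5-(3-methylbut-2-en-1-yl)-4-(triisopropylsilyloxy)phenyl]chroman-4-one
Conditions: MeOH, PPh3, DIAD, THF, 0 °C → rt
Reagents that add atoms: methanol, CO
Why: Mitsunobu etherification methylates the phenol only, because C3–H is not acidic enough to act as the pronucleophile, which avoids the C3-methylation that methyl iodide and base could cause.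

Step 12
Reactants: 15 racemic 5,7-dimethoxy-3-[2-methoxy-5-(3-methylbut-2-en-1-yl)-4-(triisopropylsilyloxy)phenyl]chroman-4-one
Product: 16 racemic 5-hydroxy-7-methoxy-3-[2-methoxy-5-(3-methylbut-2-en-1-yl)-4-(triisopropylsilyloxy)phenyl]chroman-4-one
Conditions: MgI2 (etherate), toluene/THF, 60 °C
Reagents that add atoms: none
Why: Chelation-controlled ether cleavage: magnesium binds the C4 carbonyl and the peri 5-methoxy oxygen and iodide removes that methyl by SN2, while the unchelated 7- and 2'-methoxy groups and the prenyl group should stay.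

Step 13
Reactants: 16 racemic 5-hydroxy-7-methoxy-3-[2-methoxy-5-(3-methylbut-2-en-1-yl)-4-(triisopropylsilyloxy)phenyl]chroman-4-one
Product: 17 racemic 5-(tert-butyldimethylsilyloxy)-7-methoxy-3-[2-methoxy-5-(3-methylbut-2-en-1-yl)-4-(triisopropylsilyloxy)phenyl]chroman-4-one
Conditions: TBSOTf, 2,6-lutidine, CH2Cl2, −78 → 0 °C
Reagents that add atoms: tert-butyldimethylsilyl triflate, CC(C)(C)[Si](C)(C)OS(=O)(=O)C(F)(F)F
Why: Silyl triflate silylation of the hydrogen-bonded peri phenol breaks the chelate that would slow reduction of the ketone and keeps the later ortho-hydroxybenzyl alcohol masked during the reduction.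

Step 14
Reactants: 17 racemic 5-(tert-butyldimethylsilyloxy)-7-methoxy-3-[2-methoxy-5-(3-methylbut-2-en-1-yl)-4-(triisopropylsilyloxy)phenyl]chroman-4-one
Product: 18 (3R,4R)-5-(tert-butyldimethylsilyloxy)-7-methoxy-3-[2-methoxy-5-(3-methylbut-2-en-1-yl)-4-(triisopropylsilyloxy)phenyl]chroman-4-ol (cis)
Conditions: RuCl(p-cymene)[(R,R)-TsDPEN] (5 mol %), HCO2H/Et3N (1:2), EtOAc, 40 °C
Reagents that add atoms: none
Why: Noyori–Ikariya asymmetric transfer hydrogenation with dynamic kinetic resolution: Et3N equilibrates C3 through the enol, the (R,R) catalyst delivers hydride to the face that gives the 4R alcohol (the sense known for aryl ketones), and only the 3R ketone is reduced fast, so the cis (3R,4R) alcohol should result.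

Step 15
Reactants: 18 (3R,4R)-5-(tert-butyldimethylsilyloxy)-7-methoxy-3-[2-methoxy-5-(3-methylbut-2-en-1-yl)-4-(triisopropylsilyloxy)phenyl]chroman-4-ol
Product: 19 (3R,4R)-3-[4-hydroxy-2-methoxy-5-(3-methylbut-2-en-1-yl)phenyl]-7-methoxychromane-4,5-diol
Conditions: TBAF, AcOH, THF, 0 °C; pH 7 buffer work-up
Reagents that add atoms: none
Why: Fluoride cleaves both aryl silyl ethers under acetic acid buffering, conditions that should leave the ionisable trioxygenated benzylic alcohol, the prenyl group and both stereocentres untouched.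

**Compound list**

1 | 2,4-dihydroxyphenylacetic acid | OC(=O)Cc1ccc(O)cc1O | starting material
2 | (5-bromo-2,4-dihydroxyphenyl)acetic acid | OC(=O)Cc1cc(Br)c(O)cc1O | intermediate
3 | 5-bromo-6-hydroxybenzofuran-2(3H)-one | O=C1Cc2cc(Br)c(O)cc2O1 | intermediate
4 | 5-bromo-6-(triisopropylsilyloxy)benzofuran-2(3H)-one | O=C1Cc2cc(Br)c(O[Si](C(C)C)(C(C)C)C(C)C)cc2O1 | intermediate
5 | 2-[5-bromo-2-hydroxy-4-(triisopropylsilyloxy)phenyl]-N-methoxy-N-methylacetamide | CON(C)C(=O)Cc1cc(Br)c(O[Si](C(C)C)(C(C)C)C(C)C)cc1O | intermediate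
6 | 2-[5-bromo-2-(tert-butyldimethylsilyloxy)-4-(triisopropylsilyloxy)phenyl]-N-methoxy-N-methylacetamide | CON(C)C(=O)Cc1cc(Br)c(O[Si](C(C)C)(C(C)C)C(C)C)cc1O[Si](C)(C)C(C)(C)C | intermediate
7 | tributyl(3-methylbut-2-en-1-yl)stannane | CCCC[Sn](CCCC)(CCCC)CC=C(C)C | starting material
8 | 2-[2-(tert-butyldimethylsilyloxy)-5-(3-methylbut-2-en-1-yl)-4-(triisopropylsilyloxy)phenyl]-N-methoxy-N-methylacetamide | CON(C)C(=O)Cc1cc(CC=C(C)C)c(O[Si](C(C)C)(C(C)C)C(C)C)cc1O[Si](C)(C)C(C)(C)C | intermediate
9 | 1,3,5-trimethoxybenzene | COc1cc(OC)cc(OC)c1 | starting material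
10 | 2,4,6-trimethoxyphenyllithium | [Li]c1c(OC)cc(OC)cc1OC | intermediate
11 | 2-[2-(tert-butyldimethylsilyloxy)-5-(3-methylbut-2-en-1-yl)-4-(triisopropylsilyloxy)phenyl]-1-(2,4,6-trimethoxyphenyl)ethan-1-one | COc1cc(OC)c(C(=O)Cc2cc(CC=C(C)C)c(O[Si](C(C)C)(C(C)C)C(C)C)cc2O[Si](C)(C)C(C)(C)C)c(OC)c1 | intermediate
12 | 2-diazo-2-[2-(tert-butyldimethylsilyloxy)-5-(3-methylbut-2-en-1-yl)-4-(triisopropylsilyloxy)phenyl]-1-(2,4,6-trimethoxyphenyl)ethan-1-one | COc1cc(OC)c(C(=O)C(=[N+]=[N-])c2cc(CC=C(C)C)c(O[Si](C(C)C)(C(C)C)C(C)C)cc2O[Si](C)(C)C(C)(C)C)c(OC)c1 | intermediate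
13 | racemic 3-[2-(tert-butyldimethylsilyloxy)-5-(3-methylbut-2-en-1-yl)-4-(triisopropylsilyloxy)phenyl]-5,7-dimethoxychroman-4-one | COc1cc(OC)c2c(c1)OCC(c1cc(CC=C(C)C)c(O[Si](C(C)C)(C(C)C)C(C)C)cc1O[Si](C)(C)C(C)(C)C)C2=O | intermediate
14 | racemic 3-[2-hydroxy-5-(3-methylbut-2-en-1-yl)-4-(triisopropylsilyloxy)phenyl]-5,7-dimethoxychroman-4-one | COc1cc(OC)c2c(c1)OCC(c1cc(CC=C(C)C)c(O[Si](C(C)C)(C(C)C)C(C)C)cc1O)C2=O | intermediate
15 | racemic 5,7-dimethoxy-3-[2-methoxy-5-(3-methylbut-2-en-1-yl)-4-(triisopropylsilyloxy)phenyl]chroman-4-one | COc1cc(OC)c2c(c1)OCC(c1cc(CC=C(C)C)c(O[Si](C(C)C)(C(C)C)C(C)C)cc1OC)C2=O | intermediate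
16 | racemic 5-hydroxy-7-methoxy-3-[2-methoxy-5-(3-methylbut-2-en-1-yl)-4-(triisopropylsilyloxy)phenyl]chroman-4-one | COc1cc(O)c2c(c1)OCC(c1cc(CC=C(C)C)c(O[Si](C(C)C)(C(C)C)C(C)C)cc1OC)C2=O | intermediate
17 | racemic 5-(tert-butyldimethylsilyloxy)-7-methoxy-3-[2-methoxy-5-(3-methylbut-2-en-1-yl)-4-(triisopropylsilyloxy)phenyl]chroman-4-one | COc1cc(O[Si](C)(C)C(C)(C)C)c2c(c1)OCC(c1cc(CC=C(C)C)c(O[Si](C(C)C)(C(C)C)C(C)C)cc1OC)C2=O | intermediate
18 | (3R,4R)-5-(tert-butyldimethylsilyloxy)-7-methoxy-3-[2-methoxy-5-(3-methylbut-2-en-1-yl)-4-(triisopropylsilyloxy)phenyl]chroman-4-ol | COc1cc(O[Si](C)(C)C(C)(C)C)c2c(c1)OC[C@@H](c1cc(CC=C(C)C)c(O[Si](C(C)C)(C(C)C)C(C)C)cc1OC)[C@H]2O | intermediate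
19 | (3R,4R)-3-[4-hydroxy-2-methoxy-5-(3-methylbut-2-en-1-yl)phenyl]-7-methoxychromane-4,5-diol | COc1cc(O)c2c(c1)OC[C@@H](c1cc(CC=C(C)C)c(O)cc1OC)[C@H]2O | target

**Step count**

Total steps: 15. Longest linear sequence: 15 steps (from 1 to 19; ring A component 9 enters in step 7).

**Steps most likely to fail**

Step 9. The primary methoxy C–H insertion may lose to oxonium ylide formation with a 1,2-methyl shift, to carbene dimerisation, or to attack on the prenyl alkene. The fallback builds C2 by known isoflavone chemistry and sets out from ketone 11. MgI2 (about one equivalent, toluene/THF, 60 °C) should cleave one of the two chelating ortho-methoxy groups to give 1-(2-hydroxy-4,6-dimethoxyphenyl)-2-[2-(tert-butyldimethylsilyloxy)-5-(3-methylbut-2-en-1-yl)-4-(triisopropylsilyloxy)phenyl]ethan-1-one F1. Heating with N,N-dimethylformamide dimethyl acetal in toluene should then close ring C by enaminone formation and O-cyclisation to 3-[2-(tert-butyldimethylsilyloxy)-5-(3-methylbut-2-en-1-yl)-4-(triisopropylsilyloxy)phenyl]-5,7-dimethoxy-4H-chromen-4-one F2. Conjugate reduction of this isoflavone with one equivalent of LiBH(s-Bu)3 in THF at −78 °C returns to the route at 13.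

Step 14. Hydride transfer to a ketone flanked by the peri silyloxy group may be slow, equilibration at C3 may lag behind reduction and erode the diastereo- and enantioselectivity, or the product may ionise at C4 in the formate medium. The fallback sets out from 17 and separates reduction from resolution. LiBH(s-Bu)3 in THF at −78 °C should attack anti to the C3 aryl group and give the racemic cis alcohol, that is 18 together with (3S,4S)-5-(tert-butyldimethylsilyloxy)-7-methoxy-3-[2-methoxy-5-(3-methylbut-2-en-1-yl)-4-(triisopropylsilyloxy)phenyl]chroman-4-ol F3. Preparative HPLC on a chiral stationary phase then returns the single enantiomer 18.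

Step 10. The O4' triisopropylsilyl ether may be lost alongside the O2' group, or methanolic base may open ring C by retro-oxa-Michael reaction. The fallback sets out from 13 and replaces selective deprotection by selective protection. TBAF/AcOH in THF should remove both silyl groups to give racemic 3-[2,4-dihydroxy-5-(3-methylbut-2-en-1-yl)phenyl]-5,7-dimethoxychroman-4-one F4. TIPSCl (one equivalent) with imidazole should then silylate the 4'-OH, since the 2'-OH is flanked by C3 and hydrogen-bonded to the C4 carbonyl, which returns to the route at 14.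

**Further compounds**

F1 | step 9 | 1-(2-hydroxy-4,6-dimethoxyphenyl)-2-[2-(tert-butyldimethylsilyloxy)-5-(3-methylbut-2-en-1-yl)-4-(triisopropylsilyloxy)phenyl]ethan-1-one | COc1cc(O)c(C(=O)Cc2cc(CC=C(C)C)c(O[Si](C(C)C)(C(C)C)C(C)C)cc2O[Si](C)(C)C(C)(C)C)c(OC)c1
F2 | step 9 | 3-[2-(tert-butyldimethylsilyloxy)-5-(3-methylbut-2-en-1-yl)-4-(triisopropylsilyloxy)phenyl]-5,7-dimethoxy-4H-chromen-4-one | COc1cc(OC)c2c(c1)occ(-c1cc(CC=C(C)C)c(O[Si](C(C)C)(C(C)C)C(C)C)cc1O[Si](C)(C)C(C)(C)C)c2=O
F3 | step 14 | (3S,4S)-5-(tert-butyldimethylsilyloxy)-7-methoxy-3-[2-methoxy-5-(3-methylbut-2-en-1-yl)-4-(triisopropylsilyloxy)phenyl]chroman-4-ol | COc1cc(O[Si](C)(C)C(C)(C)C)c2c(c1)OC[C@H](c1cc(CC=C(C)C)c(O[Si](C(C)C)(C(C)C)C(C)C)cc1OC)[C@@H]2O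
F4 | step 10 | racemic 3-[2,4-dihydroxy-5-(3-methylbut-2-en-1-yl)phenyl]-5,7-dimethoxychroman-4-one | COc1cc(OC)c2c(c1)OCC(c1cc(CC=C(C)C)c(O)cc1O)C2=O
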